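**Retrosynthetic overview**
1. The target is (13S)-8α-hydroxy-10-epi-labdan-15-yl acetate. In ring B (C5–C10) the tertiary C8–OH and the C9–H lie cis to each other and to the C10 methyl, which is the mark of a syn hydration of a tetrasubstituted C8=C9 alkene.
2. C8=C9 is cut into two ketone carbons, the C8 methyl ketone on the C6–C7 arm of C5 and the C9 ketone on C10, held cis on ring A. An intramolecular McMurry coupling closes ring B last.
3. The C9 ketone comes from a C9 aldehyde on C10 and a C11–C15 Grignard reagent that carries C13, made from methyl hydrogen (R)-3-methylglutarate.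
4. Quaternary C10 with C9 cis to the C5 side chain comes from an Ireland–Claisen shift of a glycolate ester on the 2β oxygen of a cyclohexenol made from (S)-α-ionone, then oxidative decarboxylation.
5. Ring order: ring A is bought with α-ionone, ring B is closed by the McMurry step; hydroboration, desilylation and acetylation finish.

Key step: step 16

Remark: the SMILES is read as the cis-fused (10-epi) labdane with H5, the C10 methyl (C20), H9 and the C8 hydroxyl all α and C13 S; labdane numbering is used throughout, and β is the face of the C5 side chain.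
Remark: (S)-α-ionone and methyl hydrogen (R)-3-methylglutarate are taken as purchasable in high enantiomeric purity; the silyl group is tert-butyldiphenylsilyl so that it survives the acidic ketal cleavage and the titanium reagent.

**Route**

Step 1
Reactants: 1 (S)-α-ionone
Product: 3 (S)-dihydro-α-ionone, via triethylsilyl enol ether 2 (not isolated)
Conditions: Et3SiH, RhCl(PPh3)3 (cat.), toluene, 50 °C; then K2CO3, MeOH, rt
Reagents that add atoms: none
Why: Rhodium-catalysed 1,4-hydrosilylation of the enone (conjugate reduction) and methanolysis of the silyl enol ether should saturate only the side-chain C=C and leave the trisubstituted ring alkene and the C5 stereocentre untouched.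

Step 2
Reactants: 3 (S)-dihydro-α-ionone
Product: 4 2-methyl-2-{2-[(1S)-2,6,6-trimethylcyclohex-2-en-1-yl]ethyl}-1,3-dioxolane
Conditions: ethylene glycol, PPTS (cat.), benzene, reflux (Dean–Stark)
Reagents that add atoms: ethylene glycol OCCO
Why: Acid-catalysed ketalisation with azeotropic removal of water masks the C8 methyl ketone for the hydride and organometallic steps, and the weak acid should not move the ring double bond.

Step 3
Reactants: 4 dioxolane
Product: 5 (4S)-3,5,5-trimethyl-4-[2-(2-methyl-1,3-dioxolan-2-yl)ethyl]cyclohex-2-en-1-one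
Conditions: t-BuOOH, Pd(OH)2/C (cat.), K2CO3, CH2Cl2, 0 °C → rt
Reagents that add atoms: tert-butyl hydroperoxide CC(C)(C)OO
Why: Radical allylic oxidation by tert-butylperoxy radicals should attack the open ring methylene C2 at the CH end of the C1=C10 alkene and give the conjugated enone, the tertiary C5–H being shielded by the gem-dimethyl group and the side chain.

Step 4
Reactants: 5 enone
Product: 6 (1S,4S)-3,5,5-trimethyl-4-[2-(2-methyl-1,3-dioxolan-2-yl)ethyl]cyclohex-2-en-1-ol (OH trans to the side chain)
Conditions: LiBH(s-Bu)3, THF, −78 °C; then NaOH, H2O2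
Reagents that add atoms: none
Why: 1,2-Reduction of the β,β-disubstituted enone by the bulky borohydride should occur on the β face of C2, away from the axial C4 methyl that guards the α face when the C5 side chain is pseudoaxial, so the new carbinol carries OH α, trans to the side chain.

Step 5
Reactants: 6 trans allylic alcohol
Product: 7 (1R,4S)-3,5,5-trimethyl-4-[2-(2-methyl-1,3-dioxolan-2-yl)ethyl]cyclohex-2-en-1-yl (benzyloxy)acetate (ester oxygen cis to the side chain)
Conditions: BnOCH2CO2H, PPh3, DIAD, THF, 0 °C → rt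
Reagents that add atoms: (benzyloxy)acetic acid OC(=O)COCc1ccccc1
Why: Mitsunobu esterification displaces the activated C2 oxygen by the carboxylate with SN2 inversion and so puts the ester oxygen on the β face, cis to the C5 side chain, while attack at the tertiary C10 end of the allyl system is sterically closed.

Step 6
Reactants: 7 cis glycolate ester
Product: 10 2-(benzyloxy)-2-{(1R,6S)-1,5,5-trimethyl-6-[2-(2-methyl-1,3-dioxolan-2-yl)ethyl]cyclohex-2-en-1-yl}acetic acid (both C9 epimers), via silyl ketene acetal 8 (not isolated), via trimethylsilyl ester 9 (not isolated)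
Conditions: LiN(SiMe3)2, Me3SiCl, Et3N, THF, −78 °C → rt, then 65 °C; aq. citric acid work-up
Reagents that add atoms: none
Why: Ireland–Claisen rearrangement, in which the chelated glycolate enolate is trapped as its silyl ketene acetal and the suprafacial [3,3] shift across C2–C1=C10 delivers C9 to C10 on the β face that carried the C2 oxygen, so that quaternary C10 is set with C9 cis to the C5 side chain and the C20 methyl α, the alkene moves to C1=C2, and the C9 configuration is of no consequence.

Step 7
Reactants: 10 α-benzyloxy acid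
Product: 11 2-hydroxy-2-{(1R,2S)-1,3,3-trimethyl-2-[2-(2-methyl-1,3-dioxolan-2-yl)ethyl]cyclohexyl}acetic acid
Conditions: H2 (1 atm), Pd/C, EtOAc, rt
Reagents that add atoms: none
Why: Heterogeneous hydrogenation should saturate the cis-disubstituted C1=C2 alkene, which creates no stereocentre, and cleave the benzyl ether by hydrogenolysis in the same operation.

Step 8
Reactants: 11 α-hydroxy acid
Product: 12 (1R,2S)-1,3,3-trimethyl-2-[2-(2-methyl-1,3-dioxolan-2-yl)ethyl]cyclohexane-1-carbaldehyde
Conditions: Pb(OAc)4, pyridine, CH2Cl2, 0 °C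
Reagents that add atoms: none
Why: Oxidative decarboxylation of the α-hydroxy acid by tetravalent lead (glycol-type cleavage) expels the carboxyl carbon as CO2 and leaves C9 as an aldehyde on quaternary C10, which cannot epimerise.

Step 9
Reactants: 13 methyl hydrogen (R)-3-methylglutarate
Product: 14 methyl (3R)-5-hydroxy-3-methylpentanoate
Conditions: BH3·SMe2, THF, 0 °C → rt; then MeOH
Reagents that add atoms: none
Why: Borane reduces the free carboxylic acid through its acyloxyborane far faster than the methyl ester, so this chemoselective reduction tells the two arms of the glutarate apart without touching the methyl-bearing centre.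

Step 10
Reactants: 14 hydroxy ester
Product: 15 methyl (3R)-5-[(tert-butyldiphenylsilyl)oxy]-3-methylpentanoate
Conditions: TBDPSCl, imidazole, DMF, rt
Reagents that add atoms: tert-butyl(chloro)diphenylsilane CC(C)(C)[Si](Cl)(c1ccccc1)c1ccccc1
Why: Silylation of the primary alcohol blocks lactonisation and gives an ether that is stable to hydride, Grignard formation, aqueous acid and low-valent titanium.

Step 11
Reactants: 15 silyloxy ester
Product: 16 (3S)-5-[(tert-butyldiphenylsilyl)oxy]-3-methylpentan-1-ol
Conditions: LiAlH4, THF, 0 °C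
Reagents that add atoms: none
Why: Hydride reduction of the ester to the primary alcohol leaves the silyl ether and the stereocentre unchanged.

Step 12
Reactants: 16 alcohol
Product: 17 {[(3R)-5-bromo-3-methylpentyl]oxy}(tert-butyl)diphenylsilane
Conditions: CBr4, PPh3, CH2Cl2, 0 °C
Reagents that add atoms: carbon tetrabromide BrC(Br)(Br)Br
Why: Appel bromination turns the primary alcohol into the bromide under neutral conditions that spare the silyl ether.

Step 13
Reactants: 12 aldehyde; 17 bromide
Product: 19 (4S)-6-[(tert-butyldiphenylsilyl)oxy]-4-methyl-1-{(1R,2S)-1,3,3-trimethyl-2-[2-(2-methyl-1,3-dioxolan-2-yl)ethyl]cyclohexyl}hexan-1-ol (C9 epimers), via Grignard reagent 18 (not isolated)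
Conditions: 17, Mg, I2 (cat.), THF, 40 °C; then 12, THF, −78 → 0 °C; aq. NH4Cl
Reagents that add atoms: none
Why: Grignard addition to the non-enolisable neopentyl aldehyde forms the C9–C11 bond, and the carbinol epimers at C9 merge in the oxidation that follows.

Step 14
Reactants: 19 C9 carbinol
Product: 20 (4S)-6-[(tert-butyldiphenylsilyl)oxy]-4-methyl-1-{(1R,2S)-1,3,3-trimethyl-2-[2-(2-methyl-1,3-dioxolan-2-yl)ethyl]cyclohexyl}hexan-1-one
Conditions: Dess–Martin periodinane, pyridine, CH2Cl2, rt
Reagents that add atoms: none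
Why: Dess–Martin oxidation converts the hindered secondary alcohol into the C9 ketone under buffered conditions that keep the ketal and the silyl ether.

Step 15
Reactants: 20 keto ketal
Product: 21 (4S)-6-[(tert-butyldiphenylsilyl)oxy]-4-methyl-1-[(1R,2S)-1,3,3-trimethyl-2-(3-oxobutyl)cyclohexyl]hexan-1-one
Conditions: 80% aq. AcOH, THF, 45 °C
Reagents that add atoms: water O
Why: Mild acid hydrolysis of the dioxolane frees the C8 methyl ketone, the silyl ether is stable to aqueous acetic acid, and no stereocentre is enolisable.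

Step 16
Reactants: 21 cis ring A diketone
Product: 22 (13S)-15-[(tert-butyldiphenylsilyl)oxy]-10-epi-labd-8-ene
Conditions: TiCl3(DME)1.5, Zn–Cu couple, DME, reflux; 21 added by syringe pump at high dilution, then continued reflux
Reagents that add atoms: none
Why: Low-valent titanium, made from trivalent titanium chloride and Zn–Cu, transfers one electron to each carbonyl, the C8 and C9 ketyls join on the metal to a titanium pinacolate, and at reflux both oxygens pass to titanium to leave the C8=C9 double bond; this is an intramolecular McMurry carbonyl coupling, well known for diketones that give tetrasubstituted cyclohexenes. Ring B closes as a six-membered ring by union of the two carbonyl carbons (in ketyl terms a 6-exo-trig addition of the C8 ketyl to the C9 carbonyl), which is free of strain because the C9 acyl group on C10 and the C6–C7–C8 arm on C5 are cis on ring A. No stereocentre is formed, and C5, C10 and C13 cannot epimerise since C10 is quaternary, C5 is not α to a carbonyl and C13 is remote. The step needs intramolecular over intermolecular coupling and full deoxygenation over arrest at the diol or plain reduction of the crowded C9 ketone. Slow addition at high dilution secures the first, and reflux together with the nearness of the unhindered C8 methyl ketyl to C9 secures the second.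

Step 17
Reactants: 22 tetrasubstituted alkene
Product: 24 (13S)-15-[(tert-butyldiphenylsilyl)oxy]-10-epi-labdan-8α-ol, via C8 alkylborane 23 (not isolated)
Conditions: BH3·THF (excess), THF, 0 °C → rt; then NaOH, H2O2, 0 → 40 °C
Reagents that add atoms: hydrogen peroxide OO
Why: Hydroboration–oxidation, in which borane should add syn across C8=C9 from the convex α face that bears the C20 methyl and H5 (ring A is folded over the β face) with boron on C8 away from quaternary C10, and oxidation with retention then gives 8α-OH and 9α-H.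

Step 18
Reactants: 24 silyl ether
Product: 25 (13S)-10-epi-labdane-8α,15-diol
Conditions: Bu4NF, THF, rt
Reagents that add atoms: none
Why: Fluoride cleaves the Si–O bond of the primary silyl ether and leaves the tertiary alcohol untouched.

Step 19
Reactants: 25 diol
Product: 26 (13S)-8α-hydroxy-10-epi-labdan-15-yl acetate
Conditions: Ac2O, pyridine, CH2Cl2, 0 °C → rt
Reagents that add atoms: acetic anhydride CC(=O)OC(C)=O
Why: Acetylation without an acyl-transfer catalyst should take the primary C15 hydroxyl only, since the tertiary C8 hydroxyl flanked by C9 and the C17 methyl is far too hindered.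

**Compound list**
1 | (S)-α-ionone | CC(=O)/C=C/[C@@H]1C(C)=CCCC1(C)C | starting material
2 | triethyl({4-[(1S)-2,6,6-trimethylcyclohex-2-en-1-yl]but-2-en-2-yl}oxy)silane (E/Z) | CC[Si](CC)(CC)OC(C)=CC[C@@H]1C(C)=CCCC1(C)C | intermediate
3 | (S)-dihydro-α-ionone, 4-[(1S)-2,6,6-trimethylcyclohex-2-en-1-yl]butan-2-one | CC(=O)CC[C@@H]1C(C)=CCCC1(C)C | intermediate
4 | 2-methyl-2-{2-[(1S)-2,6,6-trimethylcyclohex-2-en-1-yl]ethyl}-1,3-dioxolane | CC1(CC[C@@H]2C(C)=CCCC2(C)C)OCCO1 | intermediate
5 | (4S)-3,5,5-trimethyl-4-[2-(2-methyl-1,3-dioxolan-2-yl)ethyl]cyclohex-2-en-1-one | CC1(CC[C@@H]2C(C)=CC(=O)CC2(C)C)OCCO1 | intermediate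
6 | (1S,4S)-3,5,5-trimethyl-4-[2-(2-methyl-1,3-dioxolan-2-yl)ethyl]cyclohex-2-en-1-ol (trans) | CC1(CC[C@@H]2C(C)=C[C@@H](O)CC2(C)C)OCCO1 | intermediate
7 | (1R,4S)-3,5,5-trimethyl-4-[2-(2-methyl-1,3-dioxolan-2-yl)ethyl]cyclohex-2-en-1-yl (benzyloxy)acetate (cis) | CC1(CC[C@@H]2C(C)=C[C@H](OC(=O)COCc3ccccc3)CC2(C)C)OCCO1 | intermediate
8 | (Z)-trimethylsilyl ketene acetal of 7 | CC1(CC[C@@H]2C(C)=C[C@H](O/C(O[Si](C)(C)C)=C/OCc3ccccc3)CC2(C)C)OCCO1 | intermediate
9 | trimethylsilyl ester of 10 | CC1(CC[C@@H]2[C@](C)(C(OCc3ccccc3)C(=O)O[Si](C)(C)C)C=CCC2(C)C)OCCO1 | intermediate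
10 | 2-(benzyloxy)-2-{(1R,6S)-1,5,5-trimethyl-6-[2-(2-methyl-1,3-dioxolan-2-yl)ethyl]cyclohex-2-en-1-yl}acetic acid | CC1(CC[C@@H]2[C@](C)(C(OCc3ccccc3)C(=O)O)C=CCC2(C)C)OCCO1 | intermediate
11 | 2-hydroxy-2-{(1R,2S)-1,3,3-trimethyl-2-[2-(2-methyl-1,3-dioxolan-2-yl)ethyl]cyclohexyl}acetic acid | CC1(CC[C@@H]2[C@](C)(C(O)C(=O)O)CCCC2(C)C)OCCO1 | intermediate
12 | (1R,2S)-1,3,3-trimethyl-2-[2-(2-methyl-1,3-dioxolan-2-yl)ethyl]cyclohexane-1-carbaldehyde | CC1(CC[C@@H]2[C@](C)(C=O)CCCC2(C)C)OCCO1 | intermediate
13 | methyl hydrogen (R)-3-methylglutarate | OC(=O)C[C@@H](C)CC(=O)OC | starting material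
14 | methyl (3R)-5-hydroxy-3-methylpentanoate | OCC[C@@H](C)CC(=O)OC | intermediate
15 | methyl (3R)-5-[(tert-butyldiphenylsilyl)oxy]-3-methylpentanoate | CC(C)(C)[Si](c1ccccc1)(c1ccccc1)OCC[C@@H](C)CC(=O)OC | intermediate
16 | (3S)-5-[(tert-butyldiphenylsilyl)oxy]-3-methylpentan-1-ol | CC(C)(C)[Si](c1ccccc1)(c1ccccc1)OCC[C@@H](C)CCO | intermediate
17 | {[(3R)-5-bromo-3-methylpentyl]oxy}(tert-butyl)diphenylsilane | CC(C)(C)[Si](c1ccccc1)(c1ccccc1)OCC[C@@H](C)CCBr | intermediate
18 | (3R)-5-[(tert-butyldiphenylsilyl)oxy]-3-methylpentylmagnesium bromide | CC(C)(C)[Si](c1ccccc1)(c1ccccc1)OCC[C@@H](C)CC[Mg]Br | intermediate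
19 | (4S)-6-[(tert-butyldiphenylsilyl)oxy]-4-methyl-1-{(1R,2S)-1,3,3-trimethyl-2-[2-(2-methyl-1,3-dioxolan-2-yl)ethyl]cyclohexyl}hexan-1-ol | CC1(CC[C@@H]2[C@](C)(C(O)CC[C@H](C)CCO[Si](c3ccccc3)(c3ccccc3)C(C)(C)C)CCCC2(C)C)OCCO1 | intermediate
20 | (4S)-6-[(tert-butyldiphenylsilyl)oxy]-4-methyl-1-{(1R,2S)-1,3,3-trimethyl-2-[2-(2-methyl-1,3-dioxolan-2-yl)ethyl]cyclohexyl}hexan-1-one | CC1(CC[C@@H]2[C@](C)(C(=O)CC[C@H](C)CCO[Si](c3ccccc3)(c3ccccc3)C(C)(C)C)CCCC2(C)C)OCCO1 | intermediate
21 | (4S)-6-[(tert-butyldiphenylsilyl)oxy]-4-methyl-1-[(1R,2S)-1,3,3-trimethyl-2-(3-oxobutyl)cyclohexyl]hexan-1-one | CC(C)(C)[Si](c1ccccc1)(c1ccccc1)OCC[C@@H](C)CCC(=O)[C@]2(C)CCCC(C)(C)[C@@H]2CCC(C)=O | intermediate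
22 | (13S)-15-[(tert-butyldiphenylsilyl)oxy]-10-epi-labd-8-ene | CC(C)(C)[Si](c1ccccc1)(c1ccccc1)OCC[C@@H](C)CCC2=C(C)CC[C@H]3C(C)(C)CCC[C@@]23C | intermediate
23 | (13S)-15-[(tert-butyldiphenylsilyl)oxy]-10-epi-labdan-8α-ylborane | CC(C)(C)[Si](c1ccccc1)(c1ccccc1)OCC[C@@H](C)CC[C@@H]2[C@]3(C)CCCC(C)(C)[C@@H]3CC[C@@]2(C)B | intermediate
24 | (13S)-15-[(tert-butyldiphenylsilyl)oxy]-10-epi-labdan-8α-ol | CC(C)(C)[Si](c1ccccc1)(c1ccccc1)OCC[C@@H](C)CC[C@@H]2[C@]3(C)CCCC(C)(C)[C@@H]3CC[C@@]2(C)O | intermediate
25 | (13S)-10-epi-labdane-8α,15-diol | OCC[C@@H](C)CC[C@@H]1[C@]2(C)CCCC(C)(C)[C@@H]2CC[C@@]1(C)O | intermediate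
26 | (13S)-8α-hydroxy-10-epi-labdan-15-yl acetate | CC(=O)OCC[C@@H](C)CC[C@@H]1[C@]2(C)CCCC(C)(C)[C@@H]2CC[C@@]1(C)O | target

**Count and risks**
Total step count: 19. Longest linear sequence: 15 steps (steps 1–8 and 13–19); steps 9–12 make the side-chain bromide.

Steps most likely to fail:

- **Step 16 (McMurry closure).** Electron transfer may simply reduce the crowded C9 carbonyl to its carbinol, the coupling may stall at the titanium-bound diol, or two molecules may couple if addition is too fast. The fallback sets out from 21 and comes back at 22. SmI2 with HMPA and t-BuOH in THF closes ring B by addition of the C8 ketyl to the C9 carbonyl and gives the cis-8,9-diol F1. Thiophosgene and DMAP turn it into the cyclic thionocarbonate F2. Heating F2 in P(OMe)3 (Corey–Winter olefination) removes both oxygens and returns the alkene 22.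

- **Step 17 (hydroboration).** Borane may add too slowly to the tetrasubstituted alkene, so that warming lets boron migrate, or it may approach from the β face or place boron on C9. The fallback sets out from 22 and comes back at 24. Photo-oxygenation (O2, tetraphenylporphyrin, visible light, CH2Cl2; Schenck ene reaction) should put oxygen on C8 from the α face and take H11, the hydrogen geminal to the bulky C10 group, giving the 8α-hydroperoxy-9(11)-ene F3. PPh3 reduces it to the allylic alcohol F4. Hydrogenation with [Ir(cod)(PCy3)(py)]PF6 under H2 in CH2Cl2, directed by the tertiary hydroxyl, adds H9 on the α face and gives 24.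

- **Step 6 (Ireland–Claisen shift).** The ketene acetal must reach the conformer with a pseudoaxial C2–O bond, in which the migrating carbon meets the axial C4 methyl. If that is too costly, loss of the silyl group or elimination may outrun the shift. The fallback sets out from 7 and comes back at 12. K2CO3 in MeOH frees the cis allylic alcohol F5. KH and Bu3SnCH2I in THF give the stannylmethyl ether F6. n-BuLi in THF at −78 °C brings tin–lithium exchange and a suprafacial [2,3]-Wittig–Still shift of the unsubstituted CH2 to C10, giving the homoallylic alcohol F7. H2 over Pd/C saturates C1=C2 to give alcohol F8, and Dess–Martin oxidation gives aldehyde 12.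

**Further compounds**
F1 | step 16 | (13S)-15-[(tert-butyldiphenylsilyl)oxy]-10-epi-labdane-8,9-diol (hydroxyls cis, face not assigned) | CC(C)(C)[Si](c1ccccc1)(c1ccccc1)OCC[C@@H](C)CCC2(O)C(C)(O)CC[C@H]3C(C)(C)CCC[C@@]23C
F2 | step 16 | 8,9-cyclic thionocarbonate of F1 | CC(C)(C)[Si](c1ccccc1)(c1ccccc1)OCC[C@@H](C)CCC2(OC(=S)O4)C4(C)CC[C@H]3C(C)(C)CCC[C@@]23C
F3 | step 17 | (13S)-15-[(tert-butyldiphenylsilyl)oxy]-8α-hydroperoxy-10-epi-labd-9(11)-ene | CC(C)(C)[Si](c1ccccc1)(c1ccccc1)OCC[C@@H](C)CC=C2[C@]3(C)CCCC(C)(C)[C@@H]3CC[C@@]2(C)OO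
F4 | step 17 | (13S)-15-[(tert-butyldiphenylsilyl)oxy]-10-epi-labd-9(11)-en-8α-ol | CC(C)(C)[Si](c1ccccc1)(c1ccccc1)OCC[C@@H](C)CC=C2[C@]3(C)CCCC(C)(C)[C@@H]3CC[C@@]2(C)O
F5 | step 6 | (1R,4S)-3,5,5-trimethyl-4-[2-(2-methyl-1,3-dioxolan-2-yl)ethyl]cyclohex-2-en-1-ol (cis) | CC1(CC[C@@H]2C(C)=C[C@H](O)CC2(C)C)OCCO1
F6 | step 6 | tributyl({[(1R,4S)-3,5,5-trimethyl-4-[2-(2-methyl-1,3-dioxolan-2-yl)ethyl]cyclohex-2-en-1-yl]oxy}methyl)stannane | CC1(CC[C@@H]2C(C)=C[C@H](OC[Sn](CCCC)(CCCC)CCCC)CC2(C)C)OCCO1
F7 | step 6 | {(1R,6S)-1,5,5-trimethyl-6-[2-(2-methyl-1,3-dioxolan-2-yl)ethyl]cyclohex-2-en-1-yl}methanol | CC1(CC[C@@H]2[C@](C)(CO)C=CCC2(C)C)OCCO1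
F8 | step 6 | {(1R,2S)-1,3,3-trimethyl-2-[2-(2-methyl-1,3-dioxolan-2-yl)ethyl]cyclohexyl}methanol | CC1(CC[C@@H]2[C@](C)(CO)CCCC2(C)C)OCCO1
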